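## Retrosynthetic overview
1. The butenolide is formed last, by Pd/CO carbonylative lactonisation of a (Z)-3-iodoallylic alcohol. That iodide comes from a propargylic ester by one reductive operation, which also sets 3-OH, makes 17-OH and 19-OH, and releases the auxiliary.
2. The equatorial C17 comes from an epimerisable C8 aldehyde, made by Meinwald rearrangement of the 8(17)-epoxide of the exocyclic alkene.
3. Rings A and B form together by Mn(III)/Cu(II) oxidative radical bicyclisation of an acyclic α-methyl-β-keto ester dienyne that carries a chiral ester. The C4–C5 bond closes ring A, then C10–C9 closes ring B.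
4. The acyclic chain comes from a β-keto ester dianion plus an allylic bromide. The bromide comes from geranyl bromide, propyne and CH2O in one pot, followed by SeO2 oxidation.

Assumption: the sense of induction follows the usual π-stacking model of 8-phenylmenthyl esters (non-chelated radical, ketone C=O anti to the ester carbon), which for the (1S,2R,5S) auxiliary leaves the Si face of C4 open and gives the ent series; the auxiliary is bought and is recovered in step 9.

Carbons carry ent-labdane numbers. α/β refer to the standard drawing with ring A on the left, in which C20 is α.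

## Route

Step 1
Reactants: 1 geranyl bromide; 2 propyne
Product: 6 (E)-7,11-dimethyldodeca-6,10-dien-2-yn-1-yl pivalate, via 1,3-dilithiopropyne 3 (not isolated), via lithium enynide 4 (not isolated), via lithium dienynoxide 5 (not isolated)
Conditions: 2, n-BuLi (2 equiv per 2), TMEDA, Et2O–hexane, −78 °C → rt; 1, 0 °C → rt; (CH2O)n, rt; PivCl, 0 °C → rt
Reagents that add atoms: paraformaldehyde (as formaldehyde), C=O; pivaloyl chloride, CC(C)(C)C(=O)Cl
Why: Propargylation with 1,3-dilithiopropyne, in which the more nucleophilic sp3 carbanion displaces the primary allylic bromide by SN2 without touching the E-alkene, the surviving acetylide adds to formaldehyde and the lithium alkoxide is acylated in the same flask, so C11–C15 and a hydride-labile protecting group arrive in one operation (no stereocentre formed).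

Step 2
Reactants: 6 dienyne pivalate
Product: 7 (6E,10E)-12-hydroxy-7,11-dimethyldodeca-6,10-dien-2-yn-1-yl pivalate
Conditions: SeO2 (0.1 equiv), t-BuOOH (2 equiv), salicylic acid (0.1 equiv), CH2Cl2, 0 °C → rt, stopped at about 70% conversion, 6 recycled
Reagents that add atoms: tert-butyl hydroperoxide, CC(C)(C)OO (oxygen relayed by catalytic SeO2, O=[Se]=O)
Why: Sharpless-type SeO2/t-BuOOH allylic oxidation (ene reaction then [2,3]-sigmatropic shift) attacks the most accessible, electron-rich terminal isopropylidene and gives the E-allylic alcohol, while the internal alkene and the propargylic positions react more slowly.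

Step 3
Reactants: 7 allylic alcohol
Product: 8 (6E,10E)-12-bromo-7,11-dimethyldodeca-6,10-dien-2-yn-1-yl pivalate
Conditions: CBr4, PPh3, CH2Cl2, 0 °C
Reagents that add atoms: carbon tetrabromide, BrC(Br)(Br)Br
Why: Appel reaction, an SN2 displacement of the oxyphosphonium at the primary allylic carbon under neutral conditions that keeps both E-alkenes, the alkyne and the pivalate intact.

Step 4
Reactants: 9 (+)-8-phenylmenthol; 10 ethyl 2-methylacetoacetate
Product: 11 (1S,2R,5S)-8-phenylmenthyl 2-methyl-3-oxobutanoate (α-epimer mixture)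
Conditions: 10 (3 equiv), DMAP (0.3 equiv), toluene, reflux, 4 Å MS (removal of EtOH)
Reagents that add atoms: none
Why: DMAP-catalysed transesterification of an enolisable β-keto ester via its acylketene, driven by removal of ethanol, which leaves the carbinol stereocentres of the auxiliary untouched and the α-carbon as an irrelevant epimer mixture.

Step 5
Reactants: 11 auxiliary β-keto ester; 8 allylic bromide
Product: 13 (1S,2R,5S)-8-phenylmenthyl (6E,10E)-2,6,10-trimethyl-3-oxo-16-(pivaloyloxy)hexadeca-6,10-dien-14-ynoate, via sodium lithium dianion 12 (not isolated)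
Conditions: 11, NaH, THF, 0 °C; n-BuLi, 0 °C; 8, −78 → 0 °C; aq NH4Cl
Reagents that add atoms: none
Why: Weiler dianion alkylation, in which the γ-carbanion of the β-keto ester dianion is far more nucleophilic than the α-position and alkylates the allylic bromide by SN2, with retention of alkene geometry, faster than it attacks the hindered pivalate.

Step 6 (key step)
Reactants: 13 acyclic β-keto ester dienyne
Product: 17 bicyclic keto ester (3-oxo; 4α-axial CO2R*; 4β-Me; 5β-H; 9β-H; 10α-Me; 8(17)-exo-methylene; 9α-equatorial 5-pivaloyloxypent-3-ynyl chain), via C4 radical 14 (not isolated), via monocyclic C10 radical 15 (not isolated), via bicyclic C8 radical 16 (not isolated)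
Conditions: Mn(OAc)3·2H2O (2.2 equiv), Cu(OAc)2·H2O (1.0 equiv), degassed AcOH (0.1 M), 25 °C, 16 h; minor auxiliary diastereomer removed by chromatography
Reagents that add atoms: none
Why: Snider-type Mn(III)/Cu(II) oxidative radical polyene cyclisation, in which Mn(III) oxidises the enol to the electrophilic C4 radical that closes ring A (6-endo, C4–C5) and then ring B (6-endo, C10–C9) through a chair–chair array, so the two E-alkenes give the trans-decalin with 5β-H, 10α-Me and an equatorial C9 chain, the non-chelated radical places CO2R* axial (cis to C20), the π-stacked phenyl of the auxiliary covers the Re face of C4 so that Si-face bonding fixes 4S and hence the whole ent series, and Cu(II) oxidises the tertiary C8 radical to the least substituted 8(17)-alkene faster than it can add to the ester-deactivated alkyne.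

Step 7
Reactants: 17 bicyclic alkene
Product: 18 8β,17-epoxide of 17 (spiro-oxirane; O on the β face)
Conditions: m-CPBA (1.1 equiv), CH2Cl2, 0 °C
Reagents that add atoms: m-chloroperoxybenzoic acid, OOC(=O)c1cccc(Cl)c1
Why: Prilezhaev epoxidation, in which the electron-rich 1,1-disubstituted alkene reacts far faster than the alkyne or the hindered ketone (no Baeyer–Villiger at 0 °C) and the peracid comes from the β face opposite the axial C20 methyl, although this C8 configuration is erased in the next step.

Step 8
Reactants: 18 epoxide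
Product: 20 17-aldehyde with equatorial 8β-CHO and axial 8α-H, via C8-epimeric aldehyde mixture 19 (not isolated)
Conditions: BF3·OEt2 (0.3 equiv), CH2Cl2, −78 °C, 20 min; then DBU (0.6 equiv), −78 °C → rt, 6 h
Reagents that add atoms: none
Why: Meinwald rearrangement followed by base equilibration, in which BF3 ionises the epoxide at tertiary C8, a 1,2-hydride shift from C17 gives the aldehyde, and DBU epimerises C8 through the enolate to the thermodynamic equatorial formyl isomer because the axial one clashes 1,3-diaxially with the C20 methyl, which sets C8 as in the target.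

Step 9
Reactants: 20 keto ester aldehyde
Product: 23 (Z)-vinyl iodide tetraol (3α-OH; 17-OH; 19-OH; side chain CH2CH2C(I)=CHCH2OH), via alkynyl tetraol aluminate 21 (not isolated), via cyclic vinylalanate 22 (not isolated)
Conditions: Red-Al (12 equiv), THF, 0 → 60 °C; −78 °C, EtOAc; I2, THF, −78 → 0 °C; aq Rochelle salt
Reagents that add atoms: iodine, II
Why: Global hydride reduction merged with Corey-type trans-hydroalumination/iodinolysis, in which Red-Al reduces the aldehyde, the ketone (hydride from the β face, opposite the axial C19 and C20 groups, gives the equatorial 3α-OH) and both esters (freeing the auxiliary and the propargylic alkoxide), the alkoxide-bound Al–H then adds trans across the alkyne to a five-membered vinylalanate with Al on C13, and I2 cleaves the C–Al bond with retention to the Z-iodide.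

Step 10
Reactants: 23 vinyl iodide tetraol
Product: 24 14-deoxy-17-hydroxyandrographolide
Conditions: Pd(PPh3)4 (5 mol %), CO (1 atm), K2CO3 (2 equiv), THF, 50 °C
Reagents that add atoms: carbon monoxide, [C-]#[O+]
Why: Stille-type Pd(0) carbonylative lactonisation, in which oxidative addition into C–I with retention, CO insertion and capture of the acyl-Pd by the cis-disposed C15 hydroxyl (five-membered ring, strongly favoured over the remote OH groups) give the α-alkyl butenolide without touching any stereocentre.

## Compound list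
1 | geranyl bromide | CC(C)=CCC/C(C)=C/CBr | starting material
2 | propyne | CC#C | starting material
3 | 1,3-dilithiopropyne | [Li]CC#C[Li] | intermediate
4 | lithium (E)-6,10-dimethylundeca-5,9-dien-1-ynide | CC(C)=CCC/C(C)=C/CCC#C[Li] | intermediate
5 | lithium (E)-7,11-dimethyldodeca-6,10-dien-2-yn-1-oxide | CC(C)=CCC/C(C)=C/CCC#CCO[Li] | intermediate
6 | (E)-7,11-dimethyldodeca-6,10-dien-2-yn-1-yl pivalate | CC(C)=CCC/C(C)=C/CCC#CCOC(=O)C(C)(C)C | intermediate
7 | (6E,10E)-12-hydroxy-7,11-dimethyldodeca-6,10-dien-2-yn-1-yl pivalate | OC/C(C)=C/CC/C(C)=C/CCC#CCOC(=O)C(C)(C)C | intermediate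
8 | (6E,10E)-12-bromo-7,11-dimethyldodeca-6,10-dien-2-yn-1-yl pivalate | BrC/C(C)=C/CC/C(C)=C/CCC#CCOC(=O)C(C)(C)C | intermediate
9 | (+)-8-phenylmenthol, (1S,2R,5S)-5-methyl-2-(2-phenylpropan-2-yl)cyclohexanol | O[C@H]1C[C@@H](C)CC[C@@H]1C(C)(C)c1ccccc1 | starting material
10 | ethyl 2-methylacetoacetate | CCOC(=O)C(C)C(C)=O | starting material
11 | (1S,2R,5S)-8-phenylmenthyl 2-methyl-3-oxobutanoate (α-epimers) | CC(=O)C(C)C(=O)O[C@H]1C[C@@H](C)CC[C@@H]1C(C)(C)c1ccccc1 | intermediate
12 | sodium lithium α,γ-dianion of 11 | [Li+].[Na+].[CH2-]C(=O)[C-](C)C(=O)O[C@H]1C[C@@H](C)CC[C@@H]1C(C)(C)c1ccccc1 | intermediate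
13 | (1S,2R,5S)-8-phenylmenthyl (6E,10E)-2,6,10-trimethyl-3-oxo-16-(pivaloyloxy)hexadeca-6,10-dien-14-ynoate (α-epimers) | CC(C(=O)O[C@H]1C[C@@H](C)CC[C@@H]1C(C)(C)c1ccccc1)C(=O)CC/C(C)=C/CC/C(C)=C/CCC#CCOC(=O)C(C)(C)C | intermediate
14 | acyclic C4 (α-keto ester) radical | C[C](C(=O)O[C@H]1C[C@@H](C)CC[C@@H]1C(C)(C)c1ccccc1)C(=O)CC/C(C)=C/CC/C(C)=C/CCC#CCOC(=O)C(C)(C)C | intermediate
15 | monocyclic (ring A) tertiary C10 radical | C[C@]1(C(=O)O[C@H]3C[C@@H](C)CC[C@@H]3C(C)(C)c3ccccc3)[C@@H](CC/C(C)=C/CCC#CCOC(=O)C(C)(C)C)[C](C)CCC1=O | intermediate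
16 | bicyclic tertiary C8 radical | C[C@]1(C(=O)O[C@H]3C[C@@H](C)CC[C@@H]3C(C)(C)c3ccccc3)[C@H]2CC[C](C)[C@@H](CCC#CCOC(=O)C(C)(C)C)[C@]2(C)CCC1=O | intermediate
17 | trans-decalin keto ester: 3-oxo, 4α(axial)-CO2(8-phenylmenthyl), 4β-Me, 5β-H, 9β-H, 10α-Me, 8(17)-methylene, 9α-(5-pivaloyloxypent-3-ynyl) | C[C@]1(C(=O)O[C@H]3C[C@@H](C)CC[C@@H]3C(C)(C)c3ccccc3)[C@H]2CCC(=C)[C@@H](CCC#CCOC(=O)C(C)(C)C)[C@]2(C)CCC1=O | intermediate
18 | 8β,17-epoxide of 17 | C[C@]1(C(=O)O[C@H]3C[C@@H](C)CC[C@@H]3C(C)(C)c3ccccc3)[C@H]2CC[C@@]4(CO4)[C@@H](CCC#CCOC(=O)C(C)(C)C)[C@]2(C)CCC1=O | intermediate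
19 | 17-aldehyde, C8 epimer mixture | C[C@]1(C(=O)O[C@H]3C[C@@H](C)CC[C@@H]3C(C)(C)c3ccccc3)[C@H]2CCC(C=O)[C@@H](CCC#CCOC(=O)C(C)(C)C)[C@]2(C)CCC1=O | intermediate
20 | 17-aldehyde, 8β(equatorial)-CHO, 8α-H | C[C@]1(C(=O)O[C@H]3C[C@@H](C)CC[C@@H]3C(C)(C)c3ccccc3)[C@H]2CC[C@H](C=O)[C@@H](CCC#CCOC(=O)C(C)(C)C)[C@]2(C)CCC1=O | intermediate
21 | alkynyl tetraol (3α,15,17,19-tetrahydroxy-16-nor-ent-labd-13-yne; in the flask as aluminium alkoxides, drawn free) | C[C@]1(CO)[C@H]2CC[C@H](CO)[C@@H](CCC#CCO)[C@]2(C)CC[C@H]1O | intermediate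
22 | cyclic sodium vinylalanate (Al on C13, O15–Al chelate; other OH groups drawn free) | [Na+].C[C@]1(CO)[C@H]2CC[C@H](CO)[C@@H](CCC3=CCO[Al-]3(OCCOC)OCCOC)[C@]2(C)CC[C@H]1O | intermediate
23 | (13Z)-13-iodo-16-nor-ent-labd-13-ene-3α,15,17,19-tetraol | C[C@]1(CO)[C@H]2CC[C@H](CO)[C@@H](CC/C(I)=C/CO)[C@]2(C)CC[C@H]1O | intermediate
24 | 14-deoxy-17-hydroxyandrographolide, 3-[2-[(1R,2S,4aS,5R,6R,8aS)-6-hydroxy-2,5-bis(hydroxymethyl)-5,8a-dimethyldecahydronaphthalen-1-yl]ethyl]furan-2(5H)-one | C[C@]1(CO)[C@H]2CC[C@H](CO)[C@@H](CCC3=CCOC3=O)[C@]2(C)CC[C@H]1O | target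

## Step count and risks
Total steps: 10.
Longest linear sequence: 9 (steps 1, 2, 3, 5, 6, 7, 8, 9, 10); step 4 is a one-step side branch.
Stereocentres: C4, C5, C9 and C10 are set in step 6, C8 in step 8 and C3 in step 9.

**Step 6.**
- Risk: the C8 radical (or the derived cation) may be captured 5-exo by the side-chain alkyne.
- Risk: Cu(II) may oxidise the monocyclic radical 15 before ring B closes.
- Risk: Δ7 or Δ8(9) alkene isomers may form, and auxiliary control may be only about 9:1.
- Fallback: this sets out from 13 and changes both how the radical is made and how the cascade ends. NaH then PhSeCl in THF gives the α-phenylselanyl β-keto ester F1. Sunlamp photolysis of F1 in benzene runs a redox-neutral PhSe group-transfer bicyclisation. It uses the same chair–chair cascade and the same auxiliary, and both rings still form in one operation. The product is the bicyclic tertiary C8 phenyl selenide F2. H2O2/pyridine then causes selenoxide syn-elimination toward the methyl group, and the route is rejoined at 17.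

**Step 8.**
- Risk: the C8 cation may be attacked by the alkyne, or may trigger backbone shifts (9-H to C8, then C20 migration) instead of the C17 hydride shift.
- Fallback: this sets out from 17, bypasses 18 and avoids any cation. 9-BBN in THF hydroborates the 1,1-disubstituted alkene faster than the internal alkyne, from the β face, to give the C17 B-alkyl-9-BBN adduct F3. NaBO3 oxidises F3 to the axial (8-epi) 17-alcohol F4. Dess–Martin periodinane then gives the axial (8-epi) 17-aldehyde F5 and returns any C3 carbinol formed by 9-BBN to the ketone. DBU equilibration rejoins the route at 20.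

**Step 9.**
- Risk: the neopentylic, axial 8-phenylmenthyl ester may need conditions under which the vinylalanate is protonated (giving the E-allylic alcohol) or is formed with imperfect regiochemistry.
- Risk: iodinolysis in the presence of four alkoxides may be low-yielding.
- Fallback: this sets out from 20 and separates reduction from alkyne functionalisation. LiAlH4 in refluxing Et2O with aqueous work-up gives 21, isolated this time. Catalytic [Cp*Ru(MeCN)3]PF6 with Et3SiH in CH2Cl2 at 0 °C effects trans-hydrosilylation, placing silicon distal to the propargylic OH and tolerating the free alcohols, to give the (Z)-13-triethylsilyl allylic alcohol F6. NIS in (CF3)2CHOH effects iododesilylation with retention, and the route is rejoined at 23.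

## Further compounds
F1 | step 6 | α-phenylselanyl β-keto ester of 13 | CC([Se]c1ccccc1)(C(=O)O[C@H]1C[C@@H](C)CC[C@@H]1C(C)(C)c1ccccc1)C(=O)CC/C(C)=C/CC/C(C)=C/CCC#CCOC(=O)C(C)(C)C
F2 | step 6 | bicyclic tertiary C8 phenyl selenide (C8 epimers) | C[C@]1(C(=O)O[C@H]3C[C@@H](C)CC[C@@H]3C(C)(C)c3ccccc3)[C@H]2CCC(C)([Se]c3ccccc3)[C@@H](CCC#CCOC(=O)C(C)(C)C)[C@]2(C)CCC1=O
F3 | step 8 | C17 B-alkyl-9-BBN adduct (8β-H, axial CH2B) | C[C@]1(C(=O)O[C@H]3C[C@@H](C)CC[C@@H]3C(C)(C)c3ccccc3)[C@H]2CC[C@@H](CB4C5CCCC4CCC5)[C@@H](CCC#CCOC(=O)C(C)(C)C)[C@]2(C)CCC1=O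
F4 | step 8 | axial (8-epi) 17-alcohol | C[C@]1(C(=O)O[C@H]3C[C@@H](C)CC[C@@H]3C(C)(C)c3ccccc3)[C@H]2CC[C@@H](CO)[C@@H](CCC#CCOC(=O)C(C)(C)C)[C@]2(C)CCC1=O
F5 | step 8 | axial (8-epi) 17-aldehyde | C[C@]1(C(=O)O[C@H]3C[C@@H](C)CC[C@@H]3C(C)(C)c3ccccc3)[C@H]2CC[C@@H](C=O)[C@@H](CCC#CCOC(=O)C(C)(C)C)[C@]2(C)CCC1=O
F6 | step 9 | (Z)-13-triethylsilyl allylic alcohol (tetraol) | C[C@]1(CO)[C@H]2CC[C@H](CO)[C@@H](CC/C([Si](CC)(CC)CC)=C/CO)[C@]2(C)CC[C@H]1O
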